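Ring B, the dihydrofuran ring (benzofuran numbering), is cut at O1–C7a and C2–C3, which makes the O1–C2 unit the carbonyl group of a protected syringaldehyde and ring A an ortho-sulfinyl ethylarene. The key step exploits the 1,3-relation of C3 and C7a across C3a of ring A: a benzylic carbanion at C3, held and shielded by an enantiopure p-tolylsulfinyl group on C7a, adds to the aldehyde, and the new alkoxide displaces that same sulfinyl group from C7a. One operation forms both bonds of ring B and both stereocenters, and the auxiliary leaves without a trace. The precursor is an open-chain diaryl sulfoxide without oxygen at C7a; Suzuki coupling adds the propenyl group last.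

Key step: step 5

Remark on numbering: benzofuran numbering is used throughout (O1, C2, C3, C3a, C4 to C7, C7a); ring A is the benzene ring and ring B the dihydrofuran ring of the target, whose stereocenters are (2R,3R), trans.

Remark on the chemistry: the sense of the 1,4-induction is assumed from the chelate model of ortho-sulfinyl benzyllithium compounds (lithium bound to the sulfinyl oxygen, electrophile delivered to the lithium face), by which the (R)-sulfoxide should give (3R); were the sense opposite, the enantiomeric menthyl sulfinate would be used in step 2 and nothing else would change.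

Remark on materials: compounds 1, 4, 9 and 15 are taken as commercially available.

**Step 1**
Reactants: 1 4-bromo-2-methoxy-6-methylaniline
Product: 3 5-bromo-2-iodo-1-methoxy-3-methylbenzene, via arenediazonium chloride 2 (not isolated)
Conditions: NaNO2, aq. HCl, MeCN, 0 °C; then KI, 0 → 25 °C
Reagents that add atoms: potassium iodide, [K+].[I-]
Why: Diazotization–iodination (Sandmeyer-type, no copper needed for iodide) puts at the future C7a a halogen that exchanges with magnesium in preference to the C5 bromine.

**Step 2**
Reactants: 3 5-bromo-2-iodo-1-methoxy-3-methylbenzene; 4 (1S,2R,5S)-(+)-menthyl (R)-p-toluenesulfinate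
Product: 6 5-bromo-1-methoxy-3-methyl-2-[(R)-(4-methylphenyl)sulfinyl]benzene, via arylmagnesium chloride 5 (not isolated)
Conditions: i-PrMgCl·LiCl, THF, −20 °C; then 4, −40 → 0 °C
Reagents that add atoms: none
Why: Andersen sulfoxide synthesis, in which the aryl Grignard reagent from selective iodine–magnesium exchange displaces menthoxide at sulfur with inversion, so the sulfur stereocenter of 6 comes from the sulfinate.

**Step 3**
Reactants: 6 5-bromo-1-methoxy-3-methyl-2-[(R)-(4-methylphenyl)sulfinyl]benzene
Product: 8 5-bromo-1-ethyl-3-methoxy-2-[(R)-(4-methylphenyl)sulfinyl]benzene, via benzylic organolithium 7 (not isolated)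
Conditions: LiN(i-Pr)2, THF, −78 °C; then MeI, −78 °C
Reagents that add atoms: iodomethane, CI
Why: Lateral lithiation–alkylation, in which the ortho-sulfinyl group acidifies and chelates the benzylic position so that the aryl methyl group is metalated selectively and extended to ethyl without change at sulfur.

**Step 4**
Reactants: 9 syringaldehyde (4-hydroxy-3,5-dimethoxybenzaldehyde)
Product: 10 3,5-dimethoxy-4-(methoxymethoxy)benzaldehyde
Conditions: MOMCl, i-Pr2NEt, CH2Cl2, 0 → 25 °C
Reagents that add atoms: chloromethyl methyl ether, COCCl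
Why: O-alkylation of the phenol (Williamson-type) gives a base-stable acetal ether, needed because a free phenol would quench the carbanion of step 5.

**Step 5**
Reactants: 8 5-bromo-1-ethyl-3-methoxy-2-[(R)-(4-methylphenyl)sulfinyl]benzene; 10 3,5-dimethoxy-4-(methoxymethoxy)benzaldehyde
Product: 13 (2R,3R)-5-bromo-2-[3,5-dimethoxy-4-(methoxymethoxy)phenyl]-7-methoxy-3-methyl-2,3-dihydro-1-benzofuran, via benzylic organolithium 11 (not isolated), via lithium alkoxide 12 (not isolated)
Conditions: LiN(i-Pr)2 (1.05 equiv), THF, −78 °C; 10, −78 °C; then KOt-Bu, 18-crown-6, −78 → 25 °C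
Reagents that add atoms: none
Why: LiN(i-Pr)2 removes a benzylic proton of 8 to give the sulfinyl-chelated benzyllithium 11, which adds to aldehyde 10 and forms C2–C3, and the alkoxide 12, made more nucleophilic as its potassium/crown ether pair, attacks C7a ipso to sulfur and expels p-toluenesulfenate, which forms O1–C7a (addition–elimination, SNAr). The closest known reaction types are the 1,4-induced addition of ortho-sulfinyl benzyl carbanions to aldehydes and imines and the intramolecular ipso-substitution of an aryl sulfinyl group by a heteroatom anion, which closes indolines from the nitrogen adducts of the same carbanions. Ring B closes in the 5-exo-trig mode at an aromatic carbon through a spiro Meisenheimer-type intermediate. C3 is controlled by the sulfur stereocenter, since lithium is held by the sulfinyl oxygen on one face of the planar benzylic carbon while the S-tolyl group turns away and the lithium-bound aldehyde is delivered to that face; C2 is controlled by C3 in the closed transition state, where the aryl group of the aldehyde stays anti to ring A, the arrangement that ends as the trans ring. The step needs benzylic rather than ring lithiation, secured by the acidifying and chelating ortho-sulfinyl group, and ring closure faster than retro-addition, secured by the five-membered ring size, the sulfenate nucleofuge and the para bromine.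

**Step 6**
Reactants: 13 (2R,3R)-5-bromo-2-[3,5-dimethoxy-4-(methoxymethoxy)phenyl]-7-methoxy-3-methyl-2,3-dihydro-1-benzofuran
Product: 14 4-[(2R,3R)-5-bromo-7-methoxy-3-methyl-2,3-dihydro-1-benzofuran-2-yl]-2,6-dimethoxyphenol
Conditions: HCl (dilute), MeOH, 25 °C
Reagents that add atoms: none
Why: Acid-catalysed acetal exchange with methanol (MOM ether cleavage) frees the phenol under dilute acid at room temperature, where the aryl bromide and the two stereocenters should stay unchanged and no acid-sensitive propenyl group is yet present.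

**Step 7**
Reactants: 14 4-[(2R,3R)-5-bromo-7-methoxy-3-methyl-2,3-dihydro-1-benzofuran-2-yl]-2,6-dimethoxyphenol; 15 (E)-prop-1-enylboronic acid pinacol ester
Product: 16 2,6-dimethoxy-4-[(2R,3R)-7-methoxy-3-methyl-5-[(E)-prop-1-enyl]-2,3-dihydro-1-benzofuran-2-yl]phenol
Conditions: Pd(OAc)2, SPhos, K3PO4, dioxane/H2O (degassed), 80 °C
Reagents that add atoms: none
Why: Suzuki–Miyaura coupling transfers the alkenyl group with retention of its (E) geometry, the electron-rich phosphine serving oxidative addition into the electron-rich aryl bromide while the phenol is carried as its phosphate-buffered phenoxide.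

**Compound list**

1 | 4-bromo-2-methoxy-6-methylaniline | Cc1cc(Br)cc(OC)c1N | starting material
2 | 4-bromo-2-methoxy-6-methylbenzenediazonium chloride (not isolated) | Cc1cc(Br)cc(OC)c1[N+]#N.[Cl-] | intermediate
3 | 5-bromo-2-iodo-1-methoxy-3-methylbenzene | Cc1cc(Br)cc(OC)c1I | intermediate
4 | (1S,2R,5S)-(+)-menthyl (R)-p-toluenesulfinate | CC(C)[C@H]1CC[C@H](C)C[C@@H]1O[S@@](=O)c1ccc(C)cc1 | starting material
5 | (4-bromo-2-methoxy-6-methylphenyl)magnesium chloride (not isolated) | Cc1cc(Br)cc(OC)c1[Mg]Cl | intermediate
6 | 5-bromo-1-methoxy-3-methyl-2-[(R)-(4-methylphenyl)sulfinyl]benzene | Cc1cc(Br)cc(OC)c1[S@](=O)c1ccc(C)cc1 | intermediate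
7 | {5-bromo-3-methoxy-2-[(R)-(4-methylphenyl)sulfinyl]phenyl}methyllithium (not isolated) | [Li]Cc1cc(Br)cc(OC)c1[S@](=O)c1ccc(C)cc1 | intermediate
8 | 5-bromo-1-ethyl-3-methoxy-2-[(R)-(4-methylphenyl)sulfinyl]benzene | CCc1cc(Br)cc(OC)c1[S@](=O)c1ccc(C)cc1 | intermediate
9 | syringaldehyde (4-hydroxy-3,5-dimethoxybenzaldehyde) | COc1cc(C=O)cc(OC)c1O | starting material
10 | 3,5-dimethoxy-4-(methoxymethoxy)benzaldehyde | COCOc1c(OC)cc(C=O)cc1OC | intermediate
11 | 1-{5-bromo-3-methoxy-2-[(R)-(4-methylphenyl)sulfinyl]phenyl}ethyllithium, chelated and configurationally mobile at carbon (not isolated) | CC([Li])c1cc(Br)cc(OC)c1[S@](=O)c1ccc(C)cc1 | intermediate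
12 | lithium (1R,2R)-2-{5-bromo-3-methoxy-2-[(R)-(4-methylphenyl)sulfinyl]phenyl}-1-[3,5-dimethoxy-4-(methoxymethoxy)phenyl]propan-1-olate (not isolated) | [Li+].[O-][C@@H](c1cc(OC)c(OCOC)c(OC)c1)[C@H](C)c1cc(Br)cc(OC)c1[S@](=O)c1ccc(C)cc1 | intermediate
13 | (2R,3R)-5-bromo-2-[3,5-dimethoxy-4-(methoxymethoxy)phenyl]-7-methoxy-3-methyl-2,3-dihydro-1-benzofuran | Brc1cc(OC)c2c(c1)[C@@H](C)[C@H](c1cc(OC)c(OCOC)c(OC)c1)O2 | intermediate
14 | 4-[(2R,3R)-5-bromo-7-methoxy-3-methyl-2,3-dihydro-1-benzofuran-2-yl]-2,6-dimethoxyphenol | Brc1cc(OC)c2c(c1)[C@@H](C)[C@H](c1cc(OC)c(O)c(OC)c1)O2 | intermediate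
15 | (E)-prop-1-enylboronic acid pinacol ester | C/C=C/B1OC(C)(C)C(C)(C)O1 | starting material
16 | 2,6-dimethoxy-4-[(2R,3R)-7-methoxy-3-methyl-5-[(E)-prop-1-enyl]-2,3-dihydro-1-benzofuran-2-yl]phenol | C/C=C/c1cc(OC)c2c(c1)[C@@H](C)[C@H](c1cc(OC)c(O)c(OC)c1)O2 | target

**Step count**

Total: 7 steps. Longest linear sequence: 6 steps (steps 1, 2, 3, 5, 6, 7 from aniline 1); step 4 is a one-step side branch.

**Steps most likely to fail**

Step 5. The alkoxide may revert to carbanion and aldehyde before it closes the ring, which would erode the configuration at C3 and C2, or the ipso-substitution at the electron-rich ring may be too slow. The fallback sets out from 8 and 10 and separates the two bond formations. The addition alone is run with LiN(i-Pr)2 at −78 °C and quenched cold to give the sulfinyl alcohol (1R,2R)-2-{5-bromo-3-methoxy-2-[(R)-(4-methylphenyl)sulfinyl]phenyl}-1-[3,5-dimethoxy-4-(methoxymethoxy)phenyl]propan-1-ol F1, from which a minor carbinol epimer can be removed. Sulfoxide–magnesium exchange with i-PrMgCl·LiCl (one equivalent first consumed by the hydroxyl group) and quench with I2 then give the iodo alcohol (1R,2R)-2-(5-bromo-2-iodo-3-methoxyphenyl)-1-[3,5-dimethoxy-4-(methoxymethoxy)phenyl]propan-1-ol F2. Intramolecular Ullmann etherification (CuI, 1,10-phenanthroline, Cs2CO3, toluene, 100 °C) closes O1–C7a at the iodide in preference to the bromide and comes back to the route at 13.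

Step 6. The acid may ionize the donor-substituted benzylic C2–O1 ether, with ring opening or loss of the C2 configuration, while the acetal is cleaved. The fallback sets out from 9 and uses a fluoride-labile group instead. SEMCl and i-Pr2NEt give 3,5-dimethoxy-4-{[2-(trimethylsilyl)ethoxy]methoxy}benzaldehyde F3. The conditions of step 5 with 8 then give (2R,3R)-5-bromo-2-(3,5-dimethoxy-4-{[2-(trimethylsilyl)ethoxy]methoxy}phenyl)-7-methoxy-3-methyl-2,3-dihydro-1-benzofuran F4. n-Bu4NF in THF/DMPU at 60 °C removes the group by fluoride-induced fragmentation without acid and comes back to the route at 14.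

Step 7. Oxidative addition into the electron-rich, phenoxide-bearing aryl bromide may be slower than protodeboronation of the alkenyl boronate, so that coupling stalls. The fallback sets out from 14 and builds the propenyl group by carbonyl addition and elimination. n-BuLi (2.2 equiv, THF, −78 °C; phenoxide formation, then bromine–lithium exchange) and propanal give the benzylic alcohol 4-[(2R,3R)-5-(1-hydroxypropyl)-7-methoxy-3-methyl-2,3-dihydro-1-benzofuran-2-yl]-2,6-dimethoxyphenol F5 as a mixture of carbinol epimers. Acid-catalysed dehydration (KHSO4, toluene, 80 °C) should give the conjugated (E)-alkene under thermodynamic control and comes back to the route at 16.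

**Further compounds**

F1 | step 5 | (1R,2R)-2-{5-bromo-3-methoxy-2-[(R)-(4-methylphenyl)sulfinyl]phenyl}-1-[3,5-dimethoxy-4-(methoxymethoxy)phenyl]propan-1-ol | O[C@@H](c1cc(OC)c(OCOC)c(OC)c1)[C@H](C)c1cc(Br)cc(OC)c1[S@](=O)c1ccc(C)cc1
F2 | step 5 | (1R,2R)-2-(5-bromo-2-iodo-3-methoxyphenyl)-1-[3,5-dimethoxy-4-(methoxymethoxy)phenyl]propan-1-ol | O[C@@H](c1cc(OC)c(OCOC)c(OC)c1)[C@H](C)c1cc(Br)cc(OC)c1I
F3 | step 6 | 3,5-dimethoxy-4-{[2-(trimethylsilyl)ethoxy]methoxy}benzaldehyde | C[Si](C)(C)CCOCOc1c(OC)cc(C=O)cc1OC
F4 | step 6 | (2R,3R)-5-bromo-2-(3,5-dimethoxy-4-{[2-(trimethylsilyl)ethoxy]methoxy}phenyl)-7-methoxy-3-methyl-2,3-dihydro-1-benzofuran | Brc1cc(OC)c2c(c1)[C@@H](C)[C@H](c1cc(OC)c(OCOCC[Si](C)(C)C)c(OC)c1)O2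
F5 | step 7 | 4-[(2R,3R)-5-(1-hydroxypropyl)-7-methoxy-3-methyl-2,3-dihydro-1-benzofuran-2-yl]-2,6-dimethoxyphenol (carbinol epimers) | CCC(O)c1cc(OC)c2c(c1)[C@@H](C)[C@H](c1cc(OC)c(O)c(OC)c1)O2
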